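## Structural features

The target is a 2,3-diarylpropanoate. C1 is a methyl ester, C2 is the only stereocentre, (R), and carries ring A (3-bromo-5-hydroxy-4-methoxyphenyl), and C3 is a methylene carrying ring B (2,3-dibromo-4,5-dihydroxyphenyl). There are no rings beyond the two benzene rings and no neighbouring stereocentres. The stereochemical problem is therefore one tertiary carbon that is both benzylic and alpha to an ester, so its hydrogen is acidic and any basic operation after its creation threatens racemisation. The periphery is fragile too: three aryl C–Br bonds exclude Pd/C hydrogenation, aryllithium chemistry and zerovalent palladium couplings. Ring B is a catechol that oxidises to an ortho-quinone in base and air, and all three phenols activate their rings toward bromine. Ring A has the isovanillin-type oxygen pattern (methoxy para to the chain, hydroxyl meta, bromine ortho to the methoxy), which simple bromination of a vanillin-type ketone does not give. The real difficulty is building C2 as one enantiomer under non-basic conditions while carrying the bromines and phenols. The key step uses the fact that the ring A carbon bonded to C2 has the methoxy oxygen para to it: ring A is first placed on C1 as an aryl ketone and then migrates to C2 while C1, held as a ketal, rises to the ester level; ring B, on C3 and electron-poor, stays a spectator.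

## Logic of the disconnections

18 to 17: the C1–OMe ester bond and the three phenolic O–H bonds are traced back to the tartrate half-ester linkage and three O–acetyl bonds of 17. One acidic alcoholysis then does all the unmasking. The forward step must exchange a hindered secondary ester without enolising C2, so it must be acidic, never basic.

17 to 15 (through 16): the C2–aryl bond to ring A is cut and ring A is returned to C1, which drops from ester to ketal level, while C2 receives bromine in the (R) configuration. The stereocentre is thereby made in a stereospecific step from a diastereomer that can be purified, and a 2-aryl ester is simplified to an aryl ketone derivative. The forward shift must go with clean inversion and must outrun elimination toward C3 and bridging by ring B.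

15 to 13 (through 14): the C2–Br bond is cut. This leaves a ketal with no stereocentre on the chain, the chirality residing only in the twofold-symmetric diester. The forward bromination must discriminate the two faces of the derived enol ether and must not touch either arene, which is why all phenols are acetates.

13 to 10 and 12, and 12 to 11: the two ketal C–O bonds are cut, giving an achiral ketone and the silylated chiral diol. The forward ketalisation must be aprotic so that the aryl acetates are not alcoholysed.

10 to 9 and 9 to 8: the two hydrogens on C2 and C3 are removed to give the enone, and the three O–acetyl bonds are cut. The enone is the natural aldol product. The forward reduction must saturate C2=C3 while sparing three C–Br bonds and the ketone.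

8 to 4 and 7: the C2=C3 bond is cut by a retro-aldol condensation into a ring A methyl ketone and a ring B aldehyde of similar size. The forward condensation has to work on free phenols, which points to acid catalysis.

4 to 3, 2 and 1: the O–methyl bond on the oxygen para to the acetyl group is cut, then the catechol is traced to the regioisomeric methyl ether and the C–Br bond is cut. This brings ring A back to a commercial ketone. The forward sequence must brominate ortho to the free hydroxyl and later methylate only the more acidic hydroxyl.

7 to 6 and 5: the catechol is traced to its monomethyl ether and the C–Br bond para to the methoxy group is cut, reaching a commercial aldehyde. The forward bromination must go to the position para to the methoxy group.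

## Other disconnections considered

Alternative 1: The cut is the C3–aryl bond to ring B, with the C2–H bond made in the same operation. Forward, pinacol boronate A3 would transfer ring B, under Rh(acac)(C2H4)2 and one enantiomer of BINAP, to the methylene carbon of acrylate A2. The enolate held on the Rh(BINAP) fragment would then be protonated at C2 by a phenol to give the acetal-protected ester A1, and acid methanolysis would finish.
- In favour: the two aryl halves are joined convergently, the stereocentre is set catalytically in the bond-forming step, and A1 is already a methyl ester needing only acid deprotection.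
- Against: boron in A3 sits next to a bromine on a crowded ring, so transmetalation should be slow and protodeboronation competitive. Making A3 requires metalating one position of a polybrominated arene, where an ortho-bromo arylmetal can collapse to an aryne. Protonating the stabilised enolate of a 2-aryl ester enantioselectively is harder than the amido or alkyl cases, and the product can racemise in the weakly basic medium. Three C–Br bonds would also be exposed to monovalent rhodium at elevated temperature.
- Comparison: the carbon skeleton is the same; this plan makes the C3–ring B bond, the chosen plan makes the C2–ring A bond. Here the configuration depends on a kinetic, catalyst-controlled protonation whose selectivity cannot be upgraded through a diastereomer. The chosen plan passes through the crystallisable diastereomer 15 and a stereospecific shift. On step count, convergence, catalytic use of chirality and avoidance of stoichiometric AgBF4 the alternative is the better; on the final acid-only deprotection the two are equal.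

Alternative 2: The cut is the pair of aryl C–Br bonds on ring B. Forward, two equivalents of Br2 in AcOH–CH2Cl2 at low temperature would convert catechol A5 into dibromide A4, the first bromine entering para to the 5-hydroxyl and the second ortho to the 4-hydroxyl.
- In favour: ring B would be carried as a simple catechol, its fragment would be about two steps shorter, and two fewer C–Br bonds would pass through the conjugate reduction. On that last point it is the better.
- Against: after the first bromination the second must choose the position between bromine and hydroxyl over the less hindered, equally activated position between hydroxyl and the methylene, so isomer mixtures and tribromination are likely. Br2 can also oxidise a free catechol to the ortho-quinone. A free catechol on ring B beside an acetate on ring A needs differentiated phenol protection, which consumes the saving.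
- Comparison: this cut says nothing about how C2 is made and would have to be joined to another stereocentre-forming method. Both plans brominate by electrophilic substitution. The chosen plan does it early, on 5, where only two positions are open and one is clearly preferred. Step economy is roughly equal once the protecting-group differentiation is counted.

Alternative 3: The cut runs across C1=C2 of a ketene, that is the C1–OMe and C2–H bonds. Forward, ketene A7, generated from racemic acid A8 through its chloride and a tertiary amine, would add methanol in toluene at low temperature under O-acetylquinine or its pseudoenantiomer to give triacetate ester A6; acid methanolysis of the acetates would finish.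
- In favour: A8 is readily reached by benzylating a ring A arylacetic ester with a ring B benzylic bromide, which is convergent and needs no enone reduction or silver. Chirality is catalytic and the methyl ester is delivered directly. The last step, removing acetates only, is milder than exchanging a tartrate ester. On these points it is the equal or the better.
- Against: alkaloid-catalysed methanol addition to aryl alkyl ketenes is only moderately selective and needs very low temperature. A7 is too heavy to purify, so it must be made in the flask, where ammonium salts and free amine promote a racemic background addition. The bulky ortho-brominated benzyl group makes the two ketene substituents more alike in size. There is no diastereomeric intermediate through which the selectivity could be raised.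
- Comparison: both plans reach the same triacetate skeleton. Here C2 is set by kinetic protonation of an enolate under catalyst control; in the chosen plan it is set by a stereospecific shift from a purified diastereomer. The alternative should be a few steps shorter; the chosen plan is the more predictable in configuration.

Key step: step 12

Remark on the structures: ring A needs its methoxy group para and its hydroxyl meta to the side chain, the reverse of acetovanillone, so the O-methyl group is transposed after bromination (steps 2 and 3). The descriptors of 15 (4S,5S,1R) and 17 (2S,3S,2R) were rechecked and agree with inversion at C2.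

Assumption: the facial sense of the enol-ether bromination under the (4S,5S) diester is taken as the mirror image of that of (4R,5R) ketals of aryl ethyl ketones; if it proves opposite, dimethyl (2R,3R)-tartrate replaces 11 with no other change.

## Route

Step 1
Reactants: 1 acetovanillone (1-(4-hydroxy-3-methoxyphenyl)ethan-1-one)
Product: 2 1-(3-bromo-4-hydroxy-5-methoxyphenyl)ethan-1-one
Conditions: Br2 (1.05 equiv), NaOAc, AcOH, 15 °C → rt
Reagents that add atoms: bromine, BrBr
Why: Electrophilic aromatic bromination; the free 4-hydroxyl directs to its only open ortho position, and the acetate buffer suppresses HBr-catalysed enolisation so the acetyl group is not brominated.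

Step 2
Reactants: 2 1-(3-bromo-4-hydroxy-5-methoxyphenyl)ethan-1-one
Product: 3 1-(3-bromo-4,5-dihydroxyphenyl)ethan-1-one
Conditions: BBr3 (3 equiv), CH2Cl2, −78 °C → rt; then H2O
Reagents that add atoms: none
Why: Lewis-acid cleavage of an aryl methyl ether; boron binds the phenol and the neighbouring methoxy oxygen and bromide removes the methyl group by SN2, leaving the ketone and the aryl bromide untouched after aqueous work-up.

Step 3
Reactants: 3 1-(3-bromo-4,5-dihydroxyphenyl)ethan-1-one
Product: 4 1-(3-bromo-5-hydroxy-4-methoxyphenyl)ethan-1-one
Conditions: MeI (1.05 equiv), Li2CO3 (1.1 equiv), DMF, 40 °C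
Reagents that add atoms: iodomethane, CI
Why: Regioselective Williamson O-methylation; the hydroxyl para to the acetyl group and ortho to bromine is clearly the more acidic, so the weak base forms only that phenoxide and one equivalent of MeI methylates it.

Step 4
Reactants: 5 5-bromovanillin (3-bromo-4-hydroxy-5-methoxybenzaldehyde)
Product: 6 2,3-dibromo-4-hydroxy-5-methoxybenzaldehyde
Conditions: Br2 (1.2 equiv), Fe powder (cat.), NaOAc, AcOH, rt → 60 °C
Reagents that add atoms: bromine, BrBr
Why: Electrophilic aromatic bromination of a ring with two open positions; attack para to the methoxy group is favoured over the position squeezed between methoxy and formyl, giving the 2,3-dibromo pattern of ring B.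

Step 5
Reactants: 6 2,3-dibromo-4-hydroxy-5-methoxybenzaldehyde
Product: 7 2,3-dibromo-4,5-dihydroxybenzaldehyde
Conditions: BBr3 (3 equiv), CH2Cl2, −78 °C → rt; then H2O
Reagents that add atoms: none
Why: The same Lewis-acid ether cleavage as in step 2; the aldehyde is regenerated on aqueous work-up and the aryl bromides are inert.

Step 6
Reactants: 4 1-(3-bromo-5-hydroxy-4-methoxyphenyl)ethan-1-one; 7 2,3-dibromo-4,5-dihydroxybenzaldehyde
Product: 8 (2E)-1-(3-bromo-5-hydroxy-4-methoxyphenyl)-3-(2,3-dibromo-4,5-dihydroxyphenyl)prop-2-en-1-one
Conditions: HCl (g, sat.), EtOH–EtOAc, 0 °C → rt, Ar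
Reagents that add atoms: none
Why: Acid-catalysed Claisen–Schmidt condensation; the enol of 4 adds to the protonated, non-enolisable aldehyde 7 and dehydration gives the conjugated (E) enone. Acid avoids the phenoxide deactivation and catechol oxidation that base would bring.

Step 7
Reactants: 8 (2E)-1-(3-bromo-5-hydroxy-4-methoxyphenyl)-3-(2,3-dibromo-4,5-dihydroxyphenyl)prop-2-en-1-one
Product: 9 (2E)-1-(3-acetoxy-5-bromo-4-methoxyphenyl)-3-(4,5-diacetoxy-2,3-dibromophenyl)prop-2-en-1-one
Conditions: Ac2O (4.5 equiv), pyridine, DMAP (cat.), CH2Cl2, 0 °C → rt
Reagents that add atoms: acetic anhydride, CC(=O)OC(C)=O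
Why: Nucleophile-catalysed O-acylation of all three phenols; the acetates protect the catechol, deactivate both rings for the later bromination and are removable by acid.

Step 8
Reactants: 9 (2E)-1-(3-acetoxy-5-bromo-4-methoxyphenyl)-3-(4,5-diacetoxy-2,3-dibromophenyl)prop-2-en-1-one
Product: 10 1-(3-acetoxy-5-bromo-4-methoxyphenyl)-3-(4,5-diacetoxy-2,3-dibromophenyl)propan-1-one
Conditions: H2 (4 bar), RhCl(PPh3)3 (5 mol %), toluene–THF, 40 °C
Reagents that add atoms: none
Why: Homogeneous hydrogenation of the disubstituted enone double bond; RhCl(PPh3)3 does not insert into aryl C–Br bonds or reduce aryl ketones and esters under these conditions, unlike Pd/C, which would strip bromine.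

Step 9
Reactants: 11 dimethyl (2S,3S)-tartrate
Product: 12 dimethyl (2S,3S)-2,3-bis(trimethylsilyloxy)butanedioate
Conditions: Me3SiCl (2.4 equiv), Et3N (2.6 equiv), THF, 0 °C → rt; filtration, distillation
Reagents that add atoms: chlorotrimethylsilane, C[Si](C)(C)Cl
Why: Simple O-silylation of both hydroxyls; no bond to either stereocentre is touched, so the (2S,3S) configuration is kept.

Step 10
Reactants: 10 1-(3-acetoxy-5-bromo-4-methoxyphenyl)-3-(4,5-diacetoxy-2,3-dibromophenyl)propan-1-one; 12 dimethyl (2S,3S)-2,3-bis(trimethylsilyloxy)butanedioate
Product: 13 dimethyl (4S,5S)-2-(3-acetoxy-5-bromo-4-methoxyphenyl)-2-[2-(4,5-diacetoxy-2,3-dibromophenyl)ethyl]-1,3-dioxolane-4,5-dicarboxylate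
Conditions: 12 (1.5 equiv), Me3SiOTf (0.2 equiv), CH2Cl2, −20 °C → rt; pyridine quench
Reagents that add atoms: none
Why: Aprotic silyl-transfer ketalisation; Me3SiOTf activates the ketone, the two silyl ether oxygens add and loss of hexamethyldisiloxane drives the reaction, with no alcohol or water present to cleave the aryl acetates. Because the diol has a twofold axis the ketal carbon is not a stereocentre and one compound results.

Step 11
Reactants: 13 dimethyl (4S,5S)-2-(3-acetoxy-5-bromo-4-methoxyphenyl)-2-[2-(4,5-diacetoxy-2,3-dibromophenyl)ethyl]-1,3-dioxolane-4,5-dicarboxylate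
Product: 15 dimethyl (4S,5S)-2-(3-acetoxy-5-bromo-4-methoxyphenyl)-2-[(1R)-1-bromo-2-(4,5-diacetoxy-2,3-dibromophenyl)ethyl]-1,3-dioxolane-4,5-dicarboxylate, via hydroxy enol ether 14 (not isolated)
Conditions: Br2 (1.05 equiv), HBr (cat.), CH2Cl2, −20 → 0 °C, dark; recrystallisation
Reagents that add atoms: bromine, BrBr
Why: Alpha-bromination of a ketal through its enol ether: acid opens the dioxolane to 14, bromine attacks C2 and the oxocarbenium ion recloses onto the tethered hydroxyl. The (4S,5S) diester differentiates the two faces of 14; by mirror-image analogy with (4R,5R) ketals of aryl ethyl ketones, which favour the (S) bromide, the (1R) bromide should predominate and is freed from its epimer by crystallisation. Acetoxy and bromo substituents deactivate both arenes against ring bromination, and darkness avoids radical attack at the C3 methylene.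

Step 12
Reactants: 15 dimethyl (4S,5S)-2-(3-acetoxy-5-bromo-4-methoxyphenyl)-2-[(1R)-1-bromo-2-(4,5-diacetoxy-2,3-dibromophenyl)ethyl]-1,3-dioxolane-4,5-dicarboxylate
Product: 17 dimethyl (2S,3S)-2-hydroxy-3-{[(2R)-2-(3-acetoxy-5-bromo-4-methoxyphenyl)-3-(4,5-diacetoxy-2,3-dibromophenyl)propanoyl]oxy}butanedioate, via dioxolanylium tetrafluoroborate 16 (not isolated)
Conditions: AgBF4 (1.3 equiv), H2O (5 equiv), ClCH2CH2Cl, 15 → 40 °C, dark
Reagents that add atoms: water, O
Why: AgBF4 abstracts bromide from C2 while ring A, antiperiplanar to the C2–Br bond, bridges from the ketal carbon C1 to C2 through a phenonium-like transition state, so the new C2–aryl bond forms on the face opposite the leaving bromide. The charge ends on C1 as dioxolanylium ion 16, stabilised by both ring oxygens; water adds to C1 and the ortho acid opens to hydroxy ester 17 with the tartrate C–O bonds untouched. The closest known reaction type is the Lewis-acid- or silver-promoted 1,2-aryl shift of alpha-halo ketals of aryl alkyl ketones to 2-arylalkanoic esters, a semipinacol-type rearrangement, applied here to a substrate with an arylmethyl group on the migration terminus. No ring is closed, so no mode of closure arises. The one new stereocentre, C2, is controlled by the substrate: the shift is stereospecific with inversion, so the (1R) bromide gives the (2R) ester, the descriptor being kept because ring A replaces bromine on the opposite face while C1 rises from second to first CIP rank. Ring A must move faster than loss of HBr toward C3, bridging by ring B from C3, or shift of a ketal oxygen; its para methoxy group and the push of two ketal oxygens favour the aryl shift, the two bromines and two acetoxy groups make ring B a poor neighbouring group, and the absence of base disfavours elimination. Since 15 is a single diastereomer and the medium is never basic, the configuration should reach 17 intact; any acetate loosened by the HBF4 formed does not matter because step 13 removes all three.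

Step 13
Reactants: 17 dimethyl (2S,3S)-2-hydroxy-3-{[(2R)-2-(3-acetoxy-5-bromo-4-methoxyphenyl)-3-(4,5-diacetoxy-2,3-dibromophenyl)propanoyl]oxy}butanedioate
Product: 18 methyl (2R)-2-(3-bromo-5-hydroxy-4-methoxyphenyl)-3-(2,3-dibromo-4,5-dihydroxyphenyl)propanoate
Conditions: HCl (1.25 M) in MeOH, 60 °C, Ar
Reagents that add atoms: methanol, CO
Why: Acid-catalysed alcoholysis (Fischer-type transesterification) exchanges the electron-poor tartrate alkoxy group for methoxy and methanolyses the three aryl acetates in one operation. Acid does not enolise the 2-aryl ester appreciably, so C2 stays (R); the aryl bromides and the catechol are stable to acid under argon.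

## Compound list

1 | acetovanillone, 1-(4-hydroxy-3-methoxyphenyl)ethan-1-one | CC(=O)c1ccc(O)c(OC)c1 | starting material
2 | 1-(3-bromo-4-hydroxy-5-methoxyphenyl)ethan-1-one | CC(=O)c1cc(Br)c(O)c(OC)c1 | intermediate
3 | 1-(3-bromo-4,5-dihydroxyphenyl)ethan-1-one | CC(=O)c1cc(O)c(O)c(Br)c1 | intermediate
4 | 1-(3-bromo-5-hydroxy-4-methoxyphenyl)ethan-1-one | CC(=O)c1cc(O)c(OC)c(Br)c1 | intermediate
5 | 5-bromovanillin, 3-bromo-4-hydroxy-5-methoxybenzaldehyde | O=Cc1cc(Br)c(O)c(OC)c1 | starting material
6 | 2,3-dibromo-4-hydroxy-5-methoxybenzaldehyde | O=Cc1cc(OC)c(O)c(Br)c1Br | intermediate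
7 | 2,3-dibromo-4,5-dihydroxybenzaldehyde | O=Cc1cc(O)c(O)c(Br)c1Br | intermediate
8 | (2E)-1-(3-bromo-5-hydroxy-4-methoxyphenyl)-3-(2,3-dibromo-4,5-dihydroxyphenyl)prop-2-en-1-one | O=C(/C=C/c1cc(O)c(O)c(Br)c1Br)c1cc(O)c(OC)c(Br)c1 | intermediate
9 | (2E)-1-(3-acetoxy-5-bromo-4-methoxyphenyl)-3-(4,5-diacetoxy-2,3-dibromophenyl)prop-2-en-1-one | O=C(/C=C/c1cc(OC(C)=O)c(OC(C)=O)c(Br)c1Br)c1cc(OC(C)=O)c(OC)c(Br)c1 | intermediate
10 | 1-(3-acetoxy-5-bromo-4-methoxyphenyl)-3-(4,5-diacetoxy-2,3-dibromophenyl)propan-1-one | O=C(CCc1cc(OC(C)=O)c(OC(C)=O)c(Br)c1Br)c1cc(OC(C)=O)c(OC)c(Br)c1 | intermediate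
11 | dimethyl (2S,3S)-tartrate | COC(=O)[C@@H](O)[C@H](O)C(=O)OC | starting material
12 | dimethyl (2S,3S)-2,3-bis(trimethylsilyloxy)butanedioate | COC(=O)[C@@H](O[Si](C)(C)C)[C@H](O[Si](C)(C)C)C(=O)OC | intermediate
13 | dimethyl (4S,5S)-2-(3-acetoxy-5-bromo-4-methoxyphenyl)-2-[2-(4,5-diacetoxy-2,3-dibromophenyl)ethyl]-1,3-dioxolane-4,5-dicarboxylate | O1[C@H](C(=O)OC)[C@@H](C(=O)OC)OC1(c2cc(OC(C)=O)c(OC)c(Br)c2)CCc2cc(OC(C)=O)c(OC(C)=O)c(Br)c2Br | intermediate
14 | dimethyl (2S,3S)-2-{[1-(3-acetoxy-5-bromo-4-methoxyphenyl)-3-(4,5-diacetoxy-2,3-dibromophenyl)prop-1-en-1-yl]oxy}-3-hydroxybutanedioate (alkene geometry not assigned) | COC(=O)[C@@H](O)[C@H](OC(=CCc1cc(OC(C)=O)c(OC(C)=O)c(Br)c1Br)c1cc(OC(C)=O)c(OC)c(Br)c1)C(=O)OC | intermediate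
15 | dimethyl (4S,5S)-2-(3-acetoxy-5-bromo-4-methoxyphenyl)-2-[(1R)-1-bromo-2-(4,5-diacetoxy-2,3-dibromophenyl)ethyl]-1,3-dioxolane-4,5-dicarboxylate | O1[C@H](C(=O)OC)[C@@H](C(=O)OC)OC1(c2cc(OC(C)=O)c(OC)c(Br)c2)[C@@H](Cc2cc(OC(C)=O)c(OC(C)=O)c(Br)c2Br)Br | intermediate
16 | (4S,5S)-2-[(1R)-1-(3-acetoxy-5-bromo-4-methoxyphenyl)-2-(4,5-diacetoxy-2,3-dibromophenyl)ethyl]-4,5-bis(methoxycarbonyl)-1,3-dioxolan-2-ylium tetrafluoroborate | O1[C@H](C(=O)OC)[C@@H](C(=O)OC)[O+]=C1[C@H](Cc2cc(OC(C)=O)c(OC(C)=O)c(Br)c2Br)c2cc(OC(C)=O)c(OC)c(Br)c2.F[B-](F)(F)F | intermediate
17 | dimethyl (2S,3S)-2-hydroxy-3-{[(2R)-2-(3-acetoxy-5-bromo-4-methoxyphenyl)-3-(4,5-diacetoxy-2,3-dibromophenyl)propanoyl]oxy}butanedioate | O[C@H](C(=O)OC)[C@H](OC(=O)[C@H](Cc1cc(OC(C)=O)c(OC(C)=O)c(Br)c1Br)c1cc(OC(C)=O)c(OC)c(Br)c1)C(=O)OC | intermediate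
18 | methyl (2R)-2-(3-bromo-5-hydroxy-4-methoxyphenyl)-3-(2,3-dibromo-4,5-dihydroxyphenyl)propanoate | COC(=O)[C@H](Cc1cc(O)c(O)c(Br)c1Br)c1cc(O)c(OC)c(Br)c1 | target

## Step count and risk

Total step count: 13. Longest linear sequence: 10 steps (steps 1, 2, 3, 6, 7, 8, 10, 11, 12, 13).

**Step 12 (key step).** The C2–Br bond may ionise without timely participation of ring A. Its methoxy group is twisted out of conjugation by two flanking substituents and the ring also carries an acetoxy group and a bromine, so loss of HBr toward C3, bridging by ring B or erosion of the inversion could intervene. The fallback gives up the shift and sets C2 by asymmetric hydrogenation; it sets out from 4 and 7 and returns at 18. Willgerodt–Kindler reaction of 4 (S8, morpholine, 130 °C) would give 2-(3-bromo-5-hydroxy-4-methoxyphenyl)-1-(morpholin-4-yl)ethanethione F1. Hydrolysis (aqueous H2SO4–AcOH, 100 °C) would give 2-(3-bromo-5-hydroxy-4-methoxyphenyl)acetic acid F2. Perkin condensation of F2 with 7 (Ac2O, Et3N, 110 °C, the phenols being acetylated in the same pot) would give (2E)-2-(3-acetoxy-5-bromo-4-methoxyphenyl)-3-(4,5-diacetoxy-2,3-dibromophenyl)prop-2-enoic acid F3. Hydrogenation of F3 with Ru(OAc)2(BINAP) (H2 50 bar, MeOH–CH2Cl2, the ligand enantiomer chosen to deliver the 2R acid) would give (2R)-2-(3-acetoxy-5-bromo-4-methoxyphenyl)-3-(4,5-diacetoxy-2,3-dibromophenyl)propanoic acid F4. HCl in MeOH at 60 °C would then esterify F4 and remove the acetates to give 18.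

**Step 11.** Facial discrimination in the bromination of the enol ether may be weak, because the induction is carried over from simpler ketals and the chain here ends in a bulky arylmethyl group. Ring opening of the electron-poor ketal may also be slow, or bromine may attack ring A. The fallback introduces bromine before the auxiliary and sorts the stereocentre by separation; it sets out from 10 and returns at 15. CuBr2 in EtOAc–CHCl3 at reflux would convert 10 into racemic 1-(3-acetoxy-5-bromo-4-methoxyphenyl)-2-bromo-3-(4,5-diacetoxy-2,3-dibromophenyl)propan-1-one F5. Ketalisation of F5 with 12 under Me3SiOTf as in step 10 would give 15 together with its epimer, dimethyl (4S,5S)-2-(3-acetoxy-5-bromo-4-methoxyphenyl)-2-[(1S)-1-bromo-2-(4,5-diacetoxy-2,3-dibromophenyl)ethyl]-1,3-dioxolane-4,5-dicarboxylate F6. The two are diastereomers and would be separated by crystallisation or chromatography before 15 goes on to step 12.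

**Step 10.** Ketalisation may stall, because the silylated tartrate is a poor nucleophile and the aryl ketone is conjugated and hindered; long exposure to Me3SiOTf may lead to enol silylation instead. The fallback is a two-stage exchange from 10 back to 13. MeOSiMe3 with catalytic Me3SiOTf (CH2Cl2, −40 °C) would give 1-(3-acetoxy-5-bromo-4-methoxyphenyl)-3-(4,5-diacetoxy-2,3-dibromophenyl)-1,1-dimethoxypropane F7. This would be transketalised with 11 (MsOH cat., toluene, 80 °C, methanol removed over 4 Å sieves), and any phenol set free would be re-acetylated with Ac2O–pyridine in the work-up to give 13.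

**Step 8.** Hydrogenation at the hindered, ortho-brominated styryl double bond may be slow, and forcing it risks hydrogenolysis of C–Br bonds or reduction of the ketone. The fallback, from 9 back to 10, replaces hydrogenation by conjugate hydride delivery. [(Ph3P)CuH]6 in wet toluene–THF at rt would add hydride to C3 and the enolate would be protonated in the flask by the water present; the fallback passes through no new isolable compound (F0).

**Step 6.** The acid-catalysed aldol condensation may be sluggish, because the formyl carbon of 7 is flanked by an ortho bromine and deactivated by the para hydroxyl; self-condensation of 4 or acetal formation could take over. The fallback masks the phenols for a base-mediated Claisen–Schmidt condensation; it sets out from 4 and 7 and returns at 8. MOMCl and iPr2NEt (CH2Cl2, 0 °C) would give 1-[3-bromo-4-methoxy-5-(methoxymethoxy)phenyl]ethan-1-one F8 and 2,3-dibromo-4,5-bis(methoxymethoxy)benzaldehyde F9. KOH in MeOH at rt would condense them to (2E)-1-[3-bromo-4-methoxy-5-(methoxymethoxy)phenyl]-3-[2,3-dibromo-4,5-bis(methoxymethoxy)phenyl]prop-2-en-1-one F10. HCl in MeOH at rt would remove the three acetals to give 8.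

## Further compounds

F1 | step 12 | 2-(3-bromo-5-hydroxy-4-methoxyphenyl)-1-(morpholin-4-yl)ethanethione | S=C(Cc1cc(O)c(OC)c(Br)c1)N1CCOCC1
F2 | step 12 | 2-(3-bromo-5-hydroxy-4-methoxyphenyl)acetic acid | OC(=O)Cc1cc(O)c(OC)c(Br)c1
F3 | step 12 | (2E)-2-(3-acetoxy-5-bromo-4-methoxyphenyl)-3-(4,5-diacetoxy-2,3-dibromophenyl)prop-2-enoic acid | OC(=O)/C(=C/c1cc(OC(C)=O)c(OC(C)=O)c(Br)c1Br)c1cc(OC(C)=O)c(OC)c(Br)c1
F4 | step 12 | (2R)-2-(3-acetoxy-5-bromo-4-methoxyphenyl)-3-(4,5-diacetoxy-2,3-dibromophenyl)propanoic acid | OC(=O)[C@H](Cc1cc(OC(C)=O)c(OC(C)=O)c(Br)c1Br)c1cc(OC(C)=O)c(OC)c(Br)c1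
F5 | step 11 | racemic 1-(3-acetoxy-5-bromo-4-methoxyphenyl)-2-bromo-3-(4,5-diacetoxy-2,3-dibromophenyl)propan-1-one | O=C(C(Br)Cc1cc(OC(C)=O)c(OC(C)=O)c(Br)c1Br)c1cc(OC(C)=O)c(OC)c(Br)c1
F6 | step 11 | dimethyl (4S,5S)-2-(3-acetoxy-5-bromo-4-methoxyphenyl)-2-[(1S)-1-bromo-2-(4,5-diacetoxy-2,3-dibromophenyl)ethyl]-1,3-dioxolane-4,5-dicarboxylate | O1[C@H](C(=O)OC)[C@@H](C(=O)OC)OC1(c2cc(OC(C)=O)c(OC)c(Br)c2)[C@H](Cc2cc(OC(C)=O)c(OC(C)=O)c(Br)c2Br)Br
F7 | step 10 | 1-(3-acetoxy-5-bromo-4-methoxyphenyl)-3-(4,5-diacetoxy-2,3-dibromophenyl)-1,1-dimethoxypropane | COC(OC)(CCc1cc(OC(C)=O)c(OC(C)=O)c(Br)c1Br)c1cc(OC(C)=O)c(OC)c(Br)c1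
F0 | step 8 | none | none
F8 | step 6 | 1-[3-bromo-4-methoxy-5-(methoxymethoxy)phenyl]ethan-1-one | CC(=O)c1cc(OCOC)c(OC)c(Br)c1
F9 | step 6 | 2,3-dibromo-4,5-bis(methoxymethoxy)benzaldehyde | O=Cc1cc(OCOC)c(OCOC)c(Br)c1Br
F10 | step 6 | (2E)-1-[3-bromo-4-methoxy-5-(methoxymethoxy)phenyl]-3-[2,3-dibromo-4,5-bis(methoxymethoxy)phenyl]prop-2-en-1-one | O=C(/C=C/c1cc(OCOC)c(OCOC)c(Br)c1Br)c1cc(OCOC)c(OC)c(Br)c1
A1 | alternative 1 | methyl (2R)-2-[3-bromo-4-methoxy-5-(methoxymethoxy)phenyl]-3-[2,3-dibromo-4,5-bis(methoxymethoxy)phenyl]propanoate | COC(=O)[C@H](Cc1cc(OCOC)c(OCOC)c(Br)c1Br)c1cc(OCOC)c(OC)c(Br)c1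
A2 | alternative 1 | methyl 2-[3-bromo-4-methoxy-5-(methoxymethoxy)phenyl]prop-2-enoate | COC(=O)C(=C)c1cc(OCOC)c(OC)c(Br)c1
A3 | alternative 1 | 2-[2,3-dibromo-4,5-bis(methoxymethoxy)phenyl]-4,4,5,5-tetramethyl-1,3,2-dioxaborolane | CC1(C)OB(OC1(C)C)c1cc(OCOC)c(OCOC)c(Br)c1Br
A4 | alternative 2 | methyl (2R)-2-(3-acetoxy-5-bromo-4-methoxyphenyl)-3-(2,3-dibromo-4,5-dihydroxyphenyl)propanoate | COC(=O)[C@H](Cc1cc(O)c(O)c(Br)c1Br)c1cc(OC(C)=O)c(OC)c(Br)c1
A5 | alternative 2 | methyl (2R)-2-(3-acetoxy-5-bromo-4-methoxyphenyl)-3-(3,4-dihydroxyphenyl)propanoate | COC(=O)[C@H](Cc1ccc(O)c(O)c1)c1cc(OC(C)=O)c(OC)c(Br)c1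
A6 | alternative 3 | methyl (2R)-2-(3-acetoxy-5-bromo-4-methoxyphenyl)-3-(4,5-diacetoxy-2,3-dibromophenyl)propanoate | COC(=O)[C@H](Cc1cc(OC(C)=O)c(OC(C)=O)c(Br)c1Br)c1cc(OC(C)=O)c(OC)c(Br)c1
A7 | alternative 3 | 2-(3-acetoxy-5-bromo-4-methoxyphenyl)-3-(4,5-diacetoxy-2,3-dibromophenyl)prop-1-en-1-one | O=C=C(Cc1cc(OC(C)=O)c(OC(C)=O)c(Br)c1Br)c1cc(OC(C)=O)c(OC)c(Br)c1
A8 | alternative 3 | racemic 2-(3-acetoxy-5-bromo-4-methoxyphenyl)-3-(4,5-diacetoxy-2,3-dibromophenyl)propanoic acid | OC(=O)C(Cc1cc(OC(C)=O)c(OC(C)=O)c(Br)c1Br)c1cc(OC(C)=O)c(OC)c(Br)c1
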